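**Retrosynthetic overview**
1. Last bond: the C9 ester, made by acylating hydroxy ether 18 with (R)-2-methylbutanoic acid.
2. All three rings of the target close in one cascade from epoxy aldehyde 14, in the presumed biogenetic order: ten-membered carbocycle (ring A, C7–C8, allylmetal + aldehyde), then 8,12-γ-lactone (ring B), then the 5,10-oxygen bridge (ring C, 5-OH opens a 9,10-epoxide at C10 with inversion).
3. A temporary 5,12-δ-lactone ties O5 to C12 so that C5 dictates C7 and C8; translactonisation then releases 5-OH for the ether closure.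
4. Precursor 14 comes from geraniol (C1–C5, C8–C10, C14, C15), allyl acetate (C6, C7) and 2-(bromomethyl)acrylic acid (C11–C13). Stereocentres: Ru-BINAP hydrogenation (C4), Ir-catalysed allylation (C5), Sharpless epoxidation (C9, C10).
5. Ring order: dihydropyranone (temporary, RCM) → ring A → ring B → ring C.

Assumption: germacrane numbering is used (ring C1–C10; C14 = CH3 on C10; C15 = CH3 on C4; C11/C12/C13 on C7 with C12 the carbonyl; lactone C12–O–C8; ether O between C5 and C10; ester on C9), and compounds 1, 5, 8 and 19 are bought.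

**Route**

Step 1
Reactants: 1 geraniol
Product: 2 (2E)-1-[(4-methoxybenzyl)oxy]-3,7-dimethylocta-2,6-diene
Conditions: NaH, 4-methoxybenzyl chloride, Bu4NI (cat.), THF/DMF, 0 °C to rt
Reagents that add atoms: 4-methoxybenzyl chloride, COc1ccc(CCl)cc1
Why: Williamson etherification (SN2) masks O8 with a group that survives hydrogenation, hot carboxylate and metathesis and is later removed oxidatively; no stereocentre is formed.

Step 2
Reactants: 2 (2E)-1-[(4-methoxybenzyl)oxy]-3,7-dimethylocta-2,6-diene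
Product: 3 (2E,6E)-8-[(4-methoxybenzyl)oxy]-2,6-dimethylocta-2,6-dien-1-ol
Conditions: SeO2 (20 mol%), t-BuOOH (3 equiv), CH2Cl2, 0 °C to rt
Reagents that add atoms: selenium dioxide, O=[Se]=O (oxygen donor); tert-butyl hydroperoxide, CC(C)(C)OO (regenerates SeO2)
Why: Selenium dioxide allylic oxidation (ene reaction then [2,3]-shift, Sharpless–Umbreit conditions) attacks the more electron-rich terminal alkene at its (E)-methyl group and gives the (E)-allylic alcohol; no stereocentre is formed.

Step 3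
Reactants: 3 (2E,6E)-8-[(4-methoxybenzyl)oxy]-2,6-dimethylocta-2,6-dien-1-ol
Product: 4 (2S,6E)-8-[(4-methoxybenzyl)oxy]-2,6-dimethyloct-6-en-1-ol
Conditions: Ru(OAc)2[(S)-BINAP] (1 mol%), H2 (100 atm), MeOH, 25 °C
Reagents that add atoms: none
Why: Noyori hydroxyl-directed asymmetric hydrogenation reduces only the alkene next to the free CH2OH and sets C4 as S, the sense being assigned by analogy with the face selection that gives (R)-citronellol from geraniol with this ligand (the antipodal ligand is used if the 2-methyl pattern reverses it).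

Step 4
Reactants: 4 (2S,6E)-8-[(4-methoxybenzyl)oxy]-2,6-dimethyloct-6-en-1-ol; 5 allyl acetate
Product: 7 (4R,5S,9E)-11-[(4-methoxybenzyl)oxy]-5,9-dimethylundeca-1,9-dien-4-ol, via aldehyde 6 (not isolated)
Conditions: [Ir(cod)Cl]2 (2.5 mol%), (R)-BINAP (5 mol%), 4-cyano-3-nitrobenzoic acid (10 mol%), Cs2CO3 (20 mol%), THF, 100 °C
Reagents that add atoms: none
Why: Krische iridium-catalysed transfer-hydrogenative carbonyl allylation from the alcohol oxidation level forms aldehyde 6 only transiently (no epimerisation at C4) and sets C5 as R under catalyst control, overriding the Felkin preference (the ligand antipode is the one that gives the 4R carbinol).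

Step 5
Reactants: 7 (4R,5S,9E)-11-[(4-methoxybenzyl)oxy]-5,9-dimethylundeca-1,9-dien-4-ol; 8 2-(bromomethyl)prop-2-enoic acid
Product: 10 (4R,5S,9E)-11-[(4-methoxybenzyl)oxy]-5,9-dimethylundeca-1,9-dien-4-yl 2-(bromomethyl)prop-2-enoate, via 2-(bromomethyl)prop-2-enoyl bromide 9 (not isolated)
Conditions: 8, (COBr)2, DMF (cat.), CH2Cl2, 0 °C to rt; then 7, i-Pr2NEt, CH2Cl2, −20 to 0 °C
Reagents that add atoms: none
Why: Acylation of the secondary alcohol by the acyl bromide made in situ (oxalyl bromide avoids halide scrambling and the hindered amine does not attack the allylic bromide); no stereocentre is touched.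

Step 6
Reactants: 10 (4R,5S,9E)-11-[(4-methoxybenzyl)oxy]-5,9-dimethylundeca-1,9-dien-4-yl 2-(bromomethyl)prop-2-enoate
Product: 11 (6R)-3-(bromomethyl)-6-[(2S,6E)-8-[(4-methoxybenzyl)oxy]-6-methyloct-6-en-2-yl]-5,6-dihydro-2H-pyran-2-one
Conditions: second-generation Hoveyda–Grubbs catalyst [RuCl2(SIMes)(=CH-C6H4-2-OiPr)] (10 mol%), toluene (0.005 M), 80 °C
Reagents that add atoms: none
Why: Ring-closing metathesis of the vinyl group onto the 1,1-disubstituted acrylate (methacrylate-type closure to a 3-substituted dihydropyranone) holds C6 cis to the carbonyl across C7=C11, which fixes the allyl geometry for step 10; the trisubstituted alkene is inert and no stereocentre is formed.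

Step 7
Reactants: 11 (6R)-3-(bromomethyl)-6-[(2S,6E)-8-[(4-methoxybenzyl)oxy]-6-methyloct-6-en-2-yl]-5,6-dihydro-2H-pyran-2-one
Product: 12 (6R)-3-(bromomethyl)-6-[(2S,6E)-8-hydroxy-6-methyloct-6-en-2-yl]-5,6-dihydro-2H-pyran-2-one
Conditions: DDQ (1.2 equiv), CH2Cl2/pH 7 buffer (10:1), 0 °C
Reagents that add atoms: none
Why: Oxidative cleavage of the electron-rich benzyl ether by DDQ under neutral buffered conditions leaves the allylic bromide and the unsaturated lactone intact; no stereocentre is touched.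

Step 8
Reactants: 12 (6R)-3-(bromomethyl)-6-[(2S,6E)-8-hydroxy-6-methyloct-6-en-2-yl]-5,6-dihydro-2H-pyran-2-one
Product: 13 (6R)-3-(bromomethyl)-6-{(2S)-5-[(2S,3S)-3-(hydroxymethyl)-2-methyloxiran-2-yl]pentan-2-yl}-5,6-dihydro-2H-pyran-2-one
Conditions: Ti(OiPr)4 (10 mol%), L-(+)-diethyl tartrate (12 mol%), t-BuOOH (2 equiv), 4 Å MS, CH2Cl2, −20 °C
Reagents that add atoms: tert-butyl hydroperoxide, CC(C)(C)OO
Why: Sharpless asymmetric epoxidation of the (E)-trisubstituted primary allylic alcohol (geraniol-type) with the L-(+)-tartrate catalyst gives the (2S,3S)-epoxy alcohol, i.e. C9 (S) and C10 (S), independent of the remote centres; the electron-poor lactone alkene is not epoxidised.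

Step 9
Reactants: 13 (6R)-3-(bromomethyl)-6-{(2S)-5-[(2S,3S)-3-(hydroxymethyl)-2-methyloxiran-2-yl]pentan-2-yl}-5,6-dihydro-2H-pyran-2-one
Product: 14 (2R,3S)-3-{(4S)-4-[(2R)-5-(bromomethyl)-6-oxo-3,6-dihydro-2H-pyran-2-yl]pentyl}-3-methyloxirane-2-carbaldehyde
Conditions: Dess–Martin periodinane (1.3 equiv), 2,6-lutidine (3 equiv), CH2Cl2, 0 °C
Reagents that add atoms: none
Why: Dess–Martin oxidation of the primary epoxy alcohol under buffered non-nucleophilic conditions; C9 keeps its geometry (its descriptor changes from S to R only because CHO outranks C10).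

Step 10
Reactants: 14 (2R,3S)-3-{(4S)-4-[(2R)-5-(bromomethyl)-6-oxo-3,6-dihydro-2H-pyran-2-yl]pentyl}-3-methyloxirane-2-carbaldehyde
Product: 18 (4S,5R,7R,8R,9S,10R)-5,10-epoxy-9-hydroxygermacr-11(13)-en-12,8-olide, via allylchromium dichloride 15 (not isolated), via bridged delta-lactone 16 (not isolated), via epoxy gamma-lactone 17 (not isolated)
Conditions: CrCl2 (8 equiv), THF, 25 °C, 14 added over 8 h (final 0.003 M); aqueous NH4Cl work-up, crude in CH2Cl2, CSA (0.2 equiv), 0 to 25 °C
Reagents that add atoms: none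
Why: Proposed new method: CrCl2 reduces the allylic bromide to allylchromium 15, whose C7=C11 bond is held in the lactone ring with C6 trans to CH2Cr, so a chair Zimmerman–Traxler addition through C7 to the tethered aldehyde (aldehyde substituent equatorial) gives the anti adduct, i.e. C8 (R), while the seven-atom chain can bridge C5 and C7 of the lactone only in the cis sense, so C7 (R) follows from C5; the C8 alkoxide of 16 then attacks C12 and trades the bridged δ-lactone for the trans-fused γ-lactone 17, and the released 5-OH opens the protonated epoxide at tertiary C10 from inside the ring with inversion (only this mode gives a cis oxygen bridge, attack at C9 would need a trans bridge), leaving 9-OH with C9 (S) and C10 (R); the closest known reactions are the chromium-mediated Nozaki–Hiyama-type Barbier macrocyclisation of ω-formyl 2-(bromomethyl)acrylates to germacranolide α-methylene lactones, the allylation–translactonisation of 3-(bromomethyl)butenolides, and acid-catalysed transannular epoxide opening by a hydroxyl group.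

Step 11
Reactants: 18 (4S,5R,7R,8R,9S,10R)-5,10-epoxy-9-hydroxygermacr-11(13)-en-12,8-olide; 19 (2R)-2-methylbutanoic acid
Product: 21 (4S,5R,7R,8R,9S,10R)-5,10-epoxy-9-{[(2R)-2-methylbutanoyl]oxy}germacr-11(13)-en-12,8-olide (the target), via mixed anhydride 20 (not isolated)
Conditions: 19, 2,4,6-trichlorobenzoyl chloride, Et3N, toluene, 25 °C; then 18, DMAP, toluene, 40 °C
Reagents that add atoms: none
Why: Yamaguchi esterification (mixed anhydride, DMAP acyl transfer) acylates the hindered secondary 9-OH; the C9–O bond and the acid α-centre are not touched, so both configurations are retained.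

**Compound list**
1 | geraniol, (2E)-3,7-dimethylocta-2,6-dien-1-ol | CC(C)=CCC/C(C)=C/CO | starting material
2 | (2E)-1-[(4-methoxybenzyl)oxy]-3,7-dimethylocta-2,6-diene | COc1ccc(COC/C=C(\C)CCC=C(C)C)cc1 | intermediate
3 | (2E,6E)-8-[(4-methoxybenzyl)oxy]-2,6-dimethylocta-2,6-dien-1-ol | COc1ccc(COC/C=C(\C)CC/C=C(\C)CO)cc1 | intermediate
4 | (2S,6E)-8-[(4-methoxybenzyl)oxy]-2,6-dimethyloct-6-en-1-ol | COc1ccc(COC/C=C(\C)CCC[C@H](C)CO)cc1 | intermediate
5 | allyl acetate (prop-2-en-1-yl acetate) | C=CCOC(C)=O | starting material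
6 | (2S,6E)-8-[(4-methoxybenzyl)oxy]-2,6-dimethyloct-6-enal | COc1ccc(COC/C=C(\C)CCC[C@H](C)C=O)cc1 | intermediate (not isolated)
7 | (4R,5S,9E)-11-[(4-methoxybenzyl)oxy]-5,9-dimethylundeca-1,9-dien-4-ol | COc1ccc(COC/C=C(\C)CCC[C@H](C)[C@H](O)CC=C)cc1 | intermediate
8 | 2-(bromomethyl)prop-2-enoic acid | C=C(CBr)C(=O)O | starting material
9 | 2-(bromomethyl)prop-2-enoyl bromide | C=C(CBr)C(=O)Br | intermediate (not isolated)
10 | (4R,5S,9E)-11-[(4-methoxybenzyl)oxy]-5,9-dimethylundeca-1,9-dien-4-yl 2-(bromomethyl)prop-2-enoate | COc1ccc(COC/C=C(\C)CCC[C@H](C)[C@@H](CC=C)OC(=O)C(=C)CBr)cc1 | intermediate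
11 | (6R)-3-(bromomethyl)-6-[(2S,6E)-8-[(4-methoxybenzyl)oxy]-6-methyloct-6-en-2-yl]-5,6-dihydro-2H-pyran-2-one | COc1ccc(COC/C=C(\C)CCC[C@H](C)[C@H]2CC=C(CBr)C(=O)O2)cc1 | intermediate
12 | (6R)-3-(bromomethyl)-6-[(2S,6E)-8-hydroxy-6-methyloct-6-en-2-yl]-5,6-dihydro-2H-pyran-2-one | OC/C=C(\C)CCC[C@H](C)[C@H]1CC=C(CBr)C(=O)O1 | intermediate
13 | (6R)-3-(bromomethyl)-6-{(2S)-5-[(2S,3S)-3-(hydroxymethyl)-2-methyloxiran-2-yl]pentan-2-yl}-5,6-dihydro-2H-pyran-2-one | OC[C@@H]1O[C@@]1(C)CCC[C@H](C)[C@H]2CC=C(CBr)C(=O)O2 | intermediate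
14 | (2R,3S)-3-{(4S)-4-[(2R)-5-(bromomethyl)-6-oxo-3,6-dihydro-2H-pyran-2-yl]pentyl}-3-methyloxirane-2-carbaldehyde | O=C[C@@H]1O[C@@]1(C)CCC[C@H](C)[C@H]2CC=C(CBr)C(=O)O2 | intermediate
15 | allylchromium dichloride: 14 with CH2Br replaced by CH2CrCl2 (trivalent chromium, THF-solvated) | O=C[C@@H]1O[C@@]1(C)CCC[C@H](C)[C@H]2CC=C(C[Cr](Cl)Cl)C(=O)O2 | intermediate (not isolated)
16 | (4S,5R,7R,8R,9S,10S)-9,10-epoxy-8-hydroxygermacr-11(13)-en-12,5-olide (bridged δ-lactone; chromium alkoxide in the flask, drawn as the alcohol) | O[C@H]1[C@@H]2O[C@@]2(C)CCC[C@H](C)[C@H]3C[C@@H]1C(=C)C(=O)O3 | intermediate (not isolated)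
17 | (4S,5R,7R,8R,9S,10S)-9,10-epoxy-5-hydroxygermacr-11(13)-en-12,8-olide | C=C1C(=O)O[C@@H]2[C@@H]1C[C@@H](O)[C@@H](C)CCC[C@]3(C)O[C@@H]23 | intermediate (not isolated)
18 | (4S,5R,7R,8R,9S,10R)-5,10-epoxy-9-hydroxygermacr-11(13)-en-12,8-olide | C=C1C(=O)O[C@@H]2[C@@H]1C[C@H]1O[C@](C)(CCC[C@@H]1C)[C@H]2O | intermediate
19 | (2R)-2-methylbutanoic acid | CC[C@@H](C)C(=O)O | starting material
20 | (2R)-2-methylbutanoic 2,4,6-trichlorobenzoic anhydride | CC[C@@H](C)C(=O)OC(=O)c1c(Cl)cc(Cl)cc1Cl | intermediate (not isolated)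
21 | (4S,5R,7R,8R,9S,10R)-5,10-epoxy-9-{[(2R)-2-methylbutanoyl]oxy}germacr-11(13)-en-12,8-olide | C=C1C(=O)O[C@@H]2[C@@H]1C[C@H]1O[C@](C)(CCC[C@@H]1C)[C@H]2OC(=O)[C@H](C)CC | target

**Step count**
Total steps: 11. Longest linear sequence: 11 (geraniol to 21).

**Steps most likely to fail, with fallbacks**

Step 10 (cascade macrocyclisation). The bridged transition state may be too strained, a boat transition state would give the cis-lactone, and oligomerisation or premature epoxide opening can compete. The fallback drops the lactone tether and uses the conventional monocyclic closure; it sets out from 7 and comes back at 18. Alcohol 7 is silylated (Et3SiCl, imidazole) to the triethylsilyl ether F1. Cross-metathesis of F1 with commercial methyl 2-(bromomethyl)acrylate (second-generation Hoveyda–Grubbs catalyst, a methacrylate-type cross-metathesis) gives the (Z)-bromo ester F2. DDQ then frees the allylic alcohol F3, Sharpless epoxidation with L-(+)-diethyl tartrate gives the epoxy alcohol F4, and Dess–Martin oxidation gives the epoxy aldehyde F5. CrCl2 at high dilution closes ring A and the hydroxy ester lactonises to the silyl-protected epoxy lactone F6; the diastereomers are separated at this point because C7 and C8 are now set only by the macrocycle. CSA in wet CH2Cl2 removes the silyl group and the free 5-OH opens the epoxide, which gives 18.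

Step 3 (asymmetric hydrogenation of the 2-methyl allylic alcohol). Enantioselectivity and sense for this substitution pattern are less secure than for geraniol-type substrates. The fallback moves the hydrogenation to the carboxylic acid level, where (E)-2-methyl-2-alkenoic acids are a well-behaved class; it sets out from 3 and comes back at 4. MnO2 oxidises 3 to the dienal F7, NaClO2/NaH2PO4/2-methyl-2-butene gives the dienoic acid F8, hydrogenation with Ru(OAc)2[(S)-H8-BINAP] gives the saturated (S)-acid F9, and LiAlH4 reduces F9 to 4.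

Step 4 (allylation of the α-branched alcohol at 100 °C). Conversion may be slow, and diastereoselectivity or C4 integrity may suffer. The fallback replaces the redox-neutral catalytic coupling by a stoichiometric reagent-controlled addition to the isolated aldehyde; it sets out from 4 and comes back at 7. Dess–Martin oxidation gives aldehyde 6, which is isolated here. B-allyldiisopinocampheylborane (the antipode that gives the 4R carbinol) is added at −78 °C in Et2O, and oxidative work-up gives 7. No new compound is made.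

Further compounds
F1 | step 10 | triethyl{[(4R,5S,9E)-11-[(4-methoxybenzyl)oxy]-5,9-dimethylundeca-1,9-dien-4-yl]oxy}silane | COc1ccc(COC/C=C(\C)CCC[C@H](C)[C@H](O[Si](CC)(CC)CC)CC=C)cc1
F2 | step 10 | methyl (2Z,5R,6S,10E)-2-(bromomethyl)-12-[(4-methoxybenzyl)oxy]-6,10-dimethyl-5-[(triethylsilyl)oxy]dodeca-2,10-dienoate | COc1ccc(COC/C=C(\C)CCC[C@H](C)[C@H](O[Si](CC)(CC)CC)C/C=C(\CBr)C(=O)OC)cc1
F3 | step 10 | methyl (2Z,5R,6S,10E)-2-(bromomethyl)-12-hydroxy-6,10-dimethyl-5-[(triethylsilyl)oxy]dodeca-2,10-dienoate | OC/C=C(\C)CCC[C@H](C)[C@H](O[Si](CC)(CC)CC)C/C=C(\CBr)C(=O)OC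
F4 | step 10 | methyl (2Z,5R,6S)-2-(bromomethyl)-9-[(2S,3S)-3-(hydroxymethyl)-2-methyloxiran-2-yl]-6-methyl-5-[(triethylsilyl)oxy]non-2-enoate | OC[C@@H]1O[C@@]1(C)CCC[C@H](C)[C@H](O[Si](CC)(CC)CC)C/C=C(\CBr)C(=O)OC
F5 | step 10 | methyl (2Z,5R,6S)-2-(bromomethyl)-9-[(2S,3R)-3-formyl-2-methyloxiran-2-yl]-6-methyl-5-[(triethylsilyl)oxy]non-2-enoate | O=C[C@@H]1O[C@@]1(C)CCC[C@H](C)[C@H](O[Si](CC)(CC)CC)C/C=C(\CBr)C(=O)OC
F6 | step 10 | (4S,5R,7R,8R,9S,10S)-9,10-epoxy-5-[(triethylsilyl)oxy]germacr-11(13)-en-12,8-olide | C=C1C(=O)O[C@@H]2[C@@H]1C[C@@H](O[Si](CC)(CC)CC)[C@@H](C)CCC[C@]3(C)O[C@@H]23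
F7 | step 3 | (2E,6E)-8-[(4-methoxybenzyl)oxy]-2,6-dimethylocta-2,6-dienal | COc1ccc(COC/C=C(\C)CC/C=C(\C)C=O)cc1
F8 | step 3 | (2E,6E)-8-[(4-methoxybenzyl)oxy]-2,6-dimethylocta-2,6-dienoic acid | COc1ccc(COC/C=C(\C)CC/C=C(\C)C(=O)O)cc1
F9 | step 3 | (2S,6E)-8-[(4-methoxybenzyl)oxy]-2,6-dimethyloct-6-enoic acid | COc1ccc(COC/C=C(\C)CCC[C@H](C)C(=O)O)cc1
F0 | step 4 | none | none
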